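The flavone is cut through ring A at C8–C8a and C4a–C5, so that C5–C6–C7–C8 with its 1,3-related oxygens at C5 and C7 comes from an acetoacetate-derived bis-silyloxy diene and ring C from a 4-pyranone. In one operation the annulation should fuse ring A onto the C4a=C8a bond, place both phenolic oxygens and, through loss of HBr and methanol, deliver the aromatic oxidation level. The precursor is a 3-bromo-6-aryl-4H-pyran-4-one whose ring B already carries the 4',5'-diphenylmethylene ketal and the 3'-sulfate masked as its 2,2,2-trichloroethyl diester, so that the annulation is followed by a single reductive unmasking.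

Key step: step 9

Remarks:
- Flavone numbering (O1, C2 to C8a, ring B primed) is used for the ring-forming steps; pyranone numbering is used for compounds 9 to 12.
- Ar = 2,2-diphenyl-7-[(2,2,2-trichloroethoxy)sulfonyloxy]-1,3-benzodioxol-5-yl.
- The target is drawn as the free hydrogen sulfate, so it is assumed that the ammonium salt formed on deprotection is to be protonated at the end.
- Compound 1 is sold as a hydrate and is dried azeotropically before use.

Step 1
Reactants: 1 3,4,5-trihydroxybenzaldehyde; 2 dichlorodiphenylmethane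
Product: 3 7-hydroxy-2,2-diphenyl-1,3-benzodioxole-5-carbaldehyde
Conditions: Ph2O, 175 °C, N2 sweep
Reagents that add atoms: none
Why: Twofold phenol O-alkylation by the gem-dichloride (catechol ketalisation) can only bridge a vicinal OH pair, and as both pairs of the symmetric triol are equivalent a single ketal with one free outer OH should form while the aldehyde is untouched.

Step 2
Reactants: 4 2,2,2-trichloroethanol
Product: 5 2,2,2-trichloroethyl chlorosulfate
Conditions: SO2Cl2, pyridine, Et2O, −78 °C to rt; distillation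
Reagents that add atoms: sulfuryl chloride, O=S(=O)(Cl)Cl
Why: Sulfurylation of the alcohol by SO2Cl2 with pyridine (chlorosulfate formation) should stop after one substitution because the electron-poor chlorosulfate is a much weaker electrophile at low temperature.

Step 3
Reactants: 3 7-hydroxy-2,2-diphenyl-1,3-benzodioxole-5-carbaldehyde; 5 2,2,2-trichloroethyl chlorosulfate
Product: 6 6-formyl-2,2-diphenyl-1,3-benzodioxol-4-yl 2,2,2-trichloroethyl sulfate
Conditions: Et3N, DMAP, THF, 0 °C to rt
Reagents that add atoms: none
Why: DMAP-catalysed O-sulfurylation of the phenol (sulfate diester formation) installs the sulfate in a neutral form that should tolerate Lewis acids, electrophilic bromine and quinone oxidants, and the meta aldehyde does not interfere.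

Step 4
Reactants: 6 6-formyl-2,2-diphenyl-1,3-benzodioxol-4-yl 2,2,2-trichloroethyl sulfate; 7 (E)-1-methoxy-3-(trimethylsilyloxy)buta-1,3-diene
Product: 9 2-Ar-2,3-dihydro-4H-pyran-4-one (racemic), via silyl aldol adduct 8 (not isolated)
Conditions: Yb(OTf)3 (10 mol%), MeCN–CH2Cl2, 0 °C to rt; then TFA (cat.), CH2Cl2, 0 °C
Reagents that add atoms: none
Why: Lewis-acid-catalysed Mukaiyama aldol addition of the siloxydiene to the aryl aldehyde, then acid-induced oxa-Michael closure with loss of methanol (a stepwise hetero-Diels–Alder reaction), should give the dihydropyranone; its C2 stereocentre forms without control as a racemate and is erased in step 6.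

Step 5
Reactants: 9 2-Ar-2,3-dihydro-4H-pyran-4-one
Product: 10 5-bromo-2-Ar-2,3-dihydro-4H-pyran-4-one (racemic)
Conditions: NBS, CH2Cl2, 0 °C to rt, dark
Reagents that add atoms: N-bromosuccinimide, O=C1CCC(=O)N1Br
Why: Electrophilic alpha-bromination of the vinylogous ester is regiochemically unambiguous, since C5 is the only enol-ether carbon (bromine transfer, then loss of the C5 proton from the oxocarbenium ion) and the arene is deactivated by the sulfate diester.

Step 6
Reactants: 10 5-bromo-2-Ar-2,3-dihydro-4H-pyran-4-one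
Product: 12 3-bromo-6-Ar-4H-pyran-4-one, via silyl dienol ether 11 (not isolated)
Conditions: TMSOTf, Et3N, CH2Cl2, 0 °C; then DDQ, 0 °C to rt
Reagents that add atoms: none
Why: Soft enolisation gives the 4-silyloxy-2H-pyran 11, whose benzylic, oxygen-bearing C2–H should be abstracted as hydride by DDQ to a silyloxypyrylium ion that desilylates to the gamma-pyranone (DDQ dehydrogenation of a silyl enol ether, the quinone counterpart of the Saegusa oxidation), with no palladium that could insert into the C–Br bond.

Step 7
Reactants: 13 methyl acetoacetate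
Product: 14 methyl 3-(trimethylsilyloxy)but-2-enoate
Conditions: Me3SiCl, Et3N, hexane, rt; filtration, distillation
Reagents that add atoms: chlorotrimethylsilane, C[Si](C)(C)Cl
Why: O-Silylation of the enol of the beta-keto ester under amine base (silyl enol ether formation) is routine; the double-bond geometry is irrelevant.

Step 8
Reactants: 14 methyl 3-(trimethylsilyloxy)but-2-enoate
Product: 15 1-methoxy-1,3-bis(trimethylsilyloxy)buta-1,3-diene
Conditions: LDA, THF, −78 °C; Me3SiCl, −78 °C to rt; distillation, used fresh
Reagents that add atoms: chlorotrimethylsilane, C[Si](C)(C)Cl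
Why: Gamma-deprotonation by LDA gives the ester dienolate, which should be silylated on oxygen to the bis-silyloxy diene (silyl ketene acetal formation).

Step 9
Reactants: 12 3-bromo-6-Ar-4H-pyran-4-one; 15 1-methoxy-1,3-bis(trimethylsilyloxy)buta-1,3-diene
Product: 19 4',5'-O-diphenylmethylene tricetin 3'-(2,2,2-trichloroethyl sulfate), via silyloxypyrylium triflate 16 (not isolated), via vinylogous Mukaiyama adduct 17 (not isolated), via bromo enedione 18 (not isolated)
Conditions: TMSOTf (1.3 equiv), CH2Cl2, −78 °C; 15 (1.5 equiv), −78 to 0 °C; then Et3N, 0 °C to rt; MeOH, aq. NH4Cl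
Reagents that add atoms: none
Why: Proposed new method: O-silylation of 12 should give the 4-silyloxypyrylium ion 16, and the terminal CH2 of 15 should add to its unsubstituted oxygen-bearing carbon in a vinylogous Mukaiyama–Michael step (C8–C8a), giving the 2H-pyran 17 in which bromine sits on the nucleophilic carbon of a silyl enol ether. With TMSOTf still present the ester carbon is re-activated as a dioxycarbenium ion and captured by that carbon in a 6-(enolexo)-exo-trig Mukaiyama–Claisen closure (C4a–C5, ring A), and loss of MeOSiMe3 gives 18. Et3N then removes HBr across C4a–C8a by E2 (an isomer with syn H and Br can equilibrate by reversible opening of the C8a–O1 bond through the C8 enolate), and tautomerisation makes ring A aromatic with both oxygens in place. The closest known reaction types are the cycloaddition–aromatisation of 1,1-dioxygenated siloxydienes with halo-quinones and the addition of silyl enol ethers to 4-silyloxypyrylium and benzopyrylium triflates. No stereocentre survives, since the two ring-fusion centres of 18 are transient. The step needs one diene orientation and the [4+2] rather than the [3+3] mode: the first is secured by polarity and sterics (CH2 terminus to the free C8a, not to the aryl-bearing C2), the second by keeping the medium Lewis-acidic until ring closure so that the central keto-ester carbon is never an enolate.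

Step 10
Reactants: 19 4',5'-O-diphenylmethylene tricetin 3'-(2,2,2-trichloroethyl sulfate)
Product: 21 tricetin 3'-sulfate, via ammonium tricetin 3'-sulfate 20 (not isolated)
Conditions: H2 (1 atm), 10% Pd/C, HCO2NH4, MeOH–THF, rt; then aq. HCl to pH 2, 0 °C, C18 desalting
Reagents that add atoms: none
Why: Palladium-catalysed transfer hydrogenolysis should remove the trichloroethyl group by reductive dechlorination and beta-elimination and cleave the doubly benzylic C–O bonds of the ketal under buffered neutral conditions that spare the aryl sulfate monoester and the C2=C3 bond; brief cold acidification protonates the salt.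

Compound list
1 | 3,4,5-trihydroxybenzaldehyde | O=Cc1cc(O)c(O)c(O)c1 | starting material
2 | dichlorodiphenylmethane | ClC(Cl)(c1ccccc1)c1ccccc1 | starting material
3 | 7-hydroxy-2,2-diphenyl-1,3-benzodioxole-5-carbaldehyde | O=Cc1cc(O)c2OC(c3ccccc3)(c3ccccc3)Oc2c1 | intermediate
4 | 2,2,2-trichloroethanol | OCC(Cl)(Cl)Cl | starting material
5 | 2,2,2-trichloroethyl chlorosulfate | ClS(=O)(=O)OCC(Cl)(Cl)Cl | intermediate
6 | 6-formyl-2,2-diphenyl-1,3-benzodioxol-4-yl 2,2,2-trichloroethyl sulfate | O=Cc1cc(OS(=O)(=O)OCC(Cl)(Cl)Cl)c2OC(c3ccccc3)(c3ccccc3)Oc2c1 | intermediate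
7 | (E)-1-methoxy-3-(trimethylsilyloxy)buta-1,3-diene | CO/C=C/C(=C)O[Si](C)(C)C | starting material
8 | (E)-5-Ar-1-methoxy-5-(trimethylsilyloxy)pent-1-en-3-one, racemic, not isolated | CO/C=C/C(=O)CC(O[Si](C)(C)C)c1cc(OS(=O)(=O)OCC(Cl)(Cl)Cl)c2OC(c3ccccc3)(c3ccccc3)Oc2c1 | intermediate
9 | 2-Ar-2,3-dihydro-4H-pyran-4-one, racemic | O=C1C=COC(c2cc(OS(=O)(=O)OCC(Cl)(Cl)Cl)c3OC(c4ccccc4)(c4ccccc4)Oc3c2)C1 | intermediate
10 | 5-bromo-2-Ar-2,3-dihydro-4H-pyran-4-one, racemic | O=C1CC(c2cc(OS(=O)(=O)OCC(Cl)(Cl)Cl)c3OC(c4ccccc4)(c4ccccc4)Oc3c2)OC=C1Br | intermediate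
11 | 5-bromo-2-Ar-4-(trimethylsilyloxy)-2H-pyran, racemic, not isolated | C[Si](C)(C)OC1=CC(c2cc(OS(=O)(=O)OCC(Cl)(Cl)Cl)c3OC(c4ccccc4)(c4ccccc4)Oc3c2)OC=C1Br | intermediate
12 | 3-bromo-6-Ar-4H-pyran-4-one (key-step precursor) | O=c1cc(-c2cc(OS(=O)(=O)OCC(Cl)(Cl)Cl)c3OC(c4ccccc4)(c4ccccc4)Oc3c2)occ1Br | intermediate
13 | methyl acetoacetate | CC(=O)CC(=O)OC | starting material
14 | methyl 3-(trimethylsilyloxy)but-2-enoate, double-bond geometry not controlled | COC(=O)C=C(C)O[Si](C)(C)C | intermediate
15 | 1-methoxy-1,3-bis(trimethylsilyloxy)buta-1,3-diene (key-step precursor), ketene acetal geometry not controlled | COC(O[Si](C)(C)C)=CC(=C)O[Si](C)(C)C | intermediate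
16 | 3-bromo-6-Ar-4-(trimethylsilyloxy)pyrylium trifluoromethanesulfonate, not isolated | C[Si](C)(C)Oc1cc(-c2cc(OS(=O)(=O)OCC(Cl)(Cl)Cl)c3OC(c4ccccc4)(c4ccccc4)Oc3c2)[o+]cc1Br.[O-]S(=O)(=O)C(F)(F)F | intermediate
17 | methyl 4-[6-Ar-3-bromo-4-(trimethylsilyloxy)-2H-pyran-2-yl]-3-(trimethylsilyloxy)but-2-enoate, racemic, not isolated | COC(=O)C=C(O[Si](C)(C)C)CC1OC(c2cc(OS(=O)(=O)OCC(Cl)(Cl)Cl)c3OC(c4ccccc4)(c4ccccc4)Oc3c2)=CC(O[Si](C)(C)C)=C1Br | intermediate
18 | 2-Ar-4a-bromo-5-(trimethylsilyloxy)-8,8a-dihydro-4H-chromene-4,7(4aH)-dione, racemic, ring-fusion configuration not controlled, not isolated | O=C1C=C(O[Si](C)(C)C)C2(Br)C(=O)C=C(c3cc(OS(=O)(=O)OCC(Cl)(Cl)Cl)c4OC(c5ccccc5)(c5ccccc5)Oc4c3)OC2C1 | intermediate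
19 | 4',5'-O-diphenylmethylene tricetin 3'-(2,2,2-trichloroethyl sulfate), that is 5,7-dihydroxy-2-Ar-4H-chromen-4-one (key-step product) | O=c1cc(-c2cc(OS(=O)(=O)OCC(Cl)(Cl)Cl)c3OC(c4ccccc4)(c4ccccc4)Oc3c2)oc2cc(O)cc(O)c12 | intermediate
20 | ammonium tricetin 3'-sulfate, not isolated | [NH4+].[O-]S(=O)(=O)Oc1cc(-c2cc(=O)c3c(O)cc(O)cc3o2)cc(O)c1O | intermediate
21 | tricetin 3'-sulfate | O=c1cc(-c2cc(O)c(O)c(OS(=O)(=O)O)c2)oc2cc(O)cc(O)c12 | target

Total step count: 10. Longest linear sequence: 7 steps (steps 1, 3, 4, 5, 6, 9, 10).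

Steps most likely to fail

Step 9. The annulation may stall after the first C–C bond because the ester carbon is too weak an electrophile for ring closure. It may also divert to closure of the central keto-ester carbon onto C4, or lose bromine from C4a by halogen transfer before HBr is eliminated. The fallback uses known chemistry and sets out from aldehyde 3. Claisen–Schmidt condensation with purchased 1-[2-hydroxy-4,6-bis(benzyloxy)phenyl]ethanone (KOH, EtOH, rt; the meta phenoxide does not deactivate the aldehyde) should give the 2'-hydroxychalcone F1. Oxidative cyclisation (I2 cat., DMSO, 120 °C) should give the 5,7-di-O-benzyl flavone with free 3'-OH F2. Sulfurylation with 5 under the conditions of step 3 should give the trichloroethyl sulfate F3. The conditions of step 10 then cleave benzyl ethers, ketal and trichloroethyl group together, and the route is rejoined at ammonium salt 20.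

Step 6. Enolisation may be incomplete, or the silyl dienol ether may be trapped by DDQ as a stable adduct or open to an acyclic dienone, so that dehydrogenation stalls or the heterocycle is lost. The fallback sets out from 10. The dienol ether 11 is generated as before and quenched with PhSeCl (CH2Cl2, −78 °C) to give the 3-phenylselanyl ketone F4. Oxidation (H2O2, pyridine, CH2Cl2, 0 °C to rt) and syn-elimination of the selenoxide towards C2 should return the route at 12.

Step 10. Hydrogen uptake may go beyond deprotection and saturate C2=C3, or ketal cleavage may slow once chloride is released onto the catalyst. The free hydrogen sulfate may also hydrolyse during acidification. The fallback sets out from 19 and decouples the two deprotections. Zinc-mediated reductive beta-elimination (Zn dust, HCO2NH4, MeOH–THF, rt) should unmask the sulfate as the ketal-protected ammonium salt F5. Separate hydrogenolysis of the ketal (H2, Pd(OH)2/C, MeOH–THF, rt) then returns the route at 20.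

Further compounds
F1 | step 9 | (E)-1-[2-hydroxy-4,6-bis(benzyloxy)phenyl]-3-(7-hydroxy-2,2-diphenyl-1,3-benzodioxol-5-yl)prop-2-en-1-one | O=C(/C=C/c1cc(O)c2OC(c3ccccc3)(c3ccccc3)Oc2c1)c1c(O)cc(OCc2ccccc2)cc1OCc1ccccc1
F2 | step 9 | 5,7-di-O-benzyl-4',5'-O-diphenylmethylene tricetin | O=c1cc(-c2cc(O)c3OC(c4ccccc4)(c4ccccc4)Oc3c2)oc2cc(OCc3ccccc3)cc(OCc3ccccc3)c12
F3 | step 9 | 5,7-di-O-benzyl-4',5'-O-diphenylmethylene tricetin 3'-(2,2,2-trichloroethyl sulfate) | O=c1cc(-c2cc(OS(=O)(=O)OCC(Cl)(Cl)Cl)c3OC(c4ccccc4)(c4ccccc4)Oc3c2)oc2cc(OCc3ccccc3)cc(OCc3ccccc3)c12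
F4 | step 6 | 5-bromo-3-(phenylselanyl)-2-Ar-2,3-dihydro-4H-pyran-4-one, racemic, 2,3-trans expected | O=C1C([Se]c2ccccc2)C(c2cc(OS(=O)(=O)OCC(Cl)(Cl)Cl)c3OC(c4ccccc4)(c4ccccc4)Oc3c2)OC=C1Br
F5 | step 10 | ammonium 4',5'-O-diphenylmethylene tricetin 3'-sulfate | [NH4+].[O-]S(=O)(=O)Oc1cc(-c2cc(=O)c3c(O)cc(O)cc3o2)cc2OC(c3ccccc3)(c3ccccc3)Oc12
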